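## Structural features

The target is a flavone. Benzo ring A is fused through C4a–C8a to pyran-4-one ring C, which carries a methoxy group at C3 and is joined to aryl ring B by the single bond C2–C1'. There is no stereocentre, hence no adjacent stereocentres; the only stereochemical element on the way is an enol-ether double bond whose geometry is erased. Ring A has oxygen on alternate carbons (OH at C5 and C7, ring oxygen O1 on C8a), and C4a between two of them carries the C4 carbonyl. This acylphloroglucinol pattern is what Claisen folding of a 3,5,7-triketo ester gives, and the key step uses it to form C4a–C5 and then O1–C2. Ring B is 2',4',5'-trioxygenated (free OH at C2', methyl ether at C4', acetate at C5'). O2' and O5' are para, so an intermediate with one free and the other etherified is a hydroquinone monoether that an oxidant can take to a quinone. The aryl acetate is the fragile group: alkoxides, amines and hot alcohols remove it, so it goes on late and everything after it must be neutral. The real difficulty is telling four phenolic oxygens apart: O5' must be acylated while O5, O7 and O2' end free, and O7 (a vinylogous acid) is the most easily acylated while the chelated O5 is the least. A lesser difficulty is steric: C2 sits between the C3 methoxy group and the ortho-oxygenated ring B, so O1–C2 has to form at a crowded carbon.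

## Logic of the disconnections

**20 to 19.** The three benzyl–oxygen bonds at O5, O7 and O2' are cut last. Hydrogenolysis is the one deprotection that is neutral and leaves an aryl acetate alone. All three hydroxyls that must end free are then hidden under one kind of group. The forward step must not solvolyse the acetate or reduce C2=C3, so it is run in an aprotic solvent at atmospheric pressure.

**19 to 18 to 17.** The acetyl–O5' bond is cut, then the allyl–O5' bond. O5' must be the only free hydroxyl when the acetate goes on. An allyl ether is preferred to a 4-methoxybenzyl ether at O5' for two reasons: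
- Oxidative removal would expose the hydroquinone monoether 18 to the same oxidant.
- Acidic removal would rule out the acid finish that the ring-closing step benefits from.

Zerovalent palladium frees O5' with neither oxidant nor acid and leaves benzyl ethers alone. The forward demand is only that acylation of 18 be clean, which one free phenol guarantees.

**17 to 16.** The benzyl–oxygen bonds at O5 and O7 are cut. These two hydroxyls are necessarily free after ring formation, because they were chain carbonyls. This leads back to a compound whose only protecting groups are base-stable ethers on ring B. The forward step has to etherify the chelated O5, which needs forcing conditions.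

**16 to 14 (through 15).** O1–C2 and C4a–C5 are cut. Both rings A and C disappear and an open chain remains, in which C1 to C7 are a plain polyketide and all ring A oxygens are carbonyl oxygens. The forward step must fold by Claisen (C6 onto the ester) and not by aldol. It also needs C9 to be an electrophile with a leaving group and C8 to have no acidic hydrogen. The methyl enol ether at C8=C9 provides both, and its geometry is not a requirement.

**14 to 10 and 12 (through 13); 12 to 11.** The C6–C7 bond is cut. This divides the chain into a C6 diketo ester, whose terminal methyl becomes the most nucleophilic site of a trianion, and an acyl donor that holds ring B and the masked C8–C9 unit. The route becomes convergent, and 12 is one step from 11. The forward step needs an acyl donor with no acidic hydrogen (true of 10) and 1,2-addition rather than attack at the β-carbon.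

**10 to 9 to 8 to 5 and 6.** The O–CH3 bond of the enol ether is cut, the benzylic carbon is taken down one oxidation level, and the C2–C3 bond of the propanoate is cut as an aldol bond. The two-carbon unit 6 already carries the future C3 methoxy group, and its enolate adds reliably to a non-enolisable aldehyde. The forward demand is O- over C-methylation of 9.

**5 to 4 to 3 to 1.** The benzyl–O2' bond, the allyl–O5' bond and then the C5'–O bond are cut. Compound 1 already has C1', O2' and the 4'-methoxy group, and the missing oxygen is para to its phenol, the position a persulfate oxidation addresses. The forward demand is to tell apart the two hydroxyls of 3, which chelation of the 2-OH to the formyl group allows.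

## Other disconnections considered

Alternative 1: The cut is on both sides of C4 (C4a–C4 and C4–C3), with carbon monoxide as C4.
- **Forward step.** 1,5-Bis(benzyloxy)-2-iodo-3-(methoxymethoxy)benzene A1, CO and 1-[2-(benzyloxy)-4-methoxy-5-(methoxymethoxy)phenyl]-2-methoxyethan-1-one A2 would be joined by Pd(dba)2 (zerovalent palladium), Xantphos and base in a carbonylative α-arylation. This gives the open diketone A3 and closes no ring. Acid would then remove both methoxymethyl groups and cyclodehydrate, which should lead straight to 18.
- **In favour.** The union is convergent, both rings arrive with their final protecting pattern, and no folding-mode question arises. From A3 to 20 is three operations against five from 14; on endgame economy this alternative is the better one.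
- **Against.** The iodide A1 has two ortho alkoxy groups, so formation and capture of the aroyl–palladium species are hindered and direct arylation without CO may compete. Enolates of α-alkoxy ketones are less usual partners. CO has to be handled. A1 needs a regiodefined iodination between two different ethers, and A2 needs a two-carbon homologation of an aldehyde such as 5.
- **Comparison.** On structure, both plans rest on the symmetry of ring A, but the chosen plan makes that ring from 11 while this one buys it. On mechanism, the chosen plan uses carbonyl condensations without a transition metal, against a three-component catalytic cycle at a congested centre. The total number of operations is about the same; the longest linear sequence is shorter here, a point for this alternative.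

Alternative 2: The cut is C3–C4 and O1–C8a.
- **Forward step.** The lithium enolate of 1-[5-(allyloxy)-2-(benzyloxy)-4-methoxyphenyl]-2-methoxyethan-1-one A4 (excess LiN(SiMe3)2, THF) would be C-acylated by 2,4,6-trifluorobenzoyl chloride A5. The diketonate oxygen would then displace an ortho fluoride to give the 5,7-difluoroflavone A6 in one flask.
- **In favour.** Both bonds of ring C form in one operation from a commercial ring A unit, and the two ortho fluorides are equivalent, so the closure is unambiguous. The route is probably about two operations shorter than the chosen one; on step economy this alternative is the better one.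
- **Against.** The C5 and C7 oxygens must be brought in afterwards by two intermolecular displacements with NaOCH2Ph to reach 17. The second is slowed by the first alkoxy group, and the alkoxide can also attack C2 of the pyranone. O-acylation can compete in the key step, and A4 needs the same homologation as A2.
- **Comparison.** On mechanism the two plans are equal in kind: each closes ring C by an oxygen nucleophile expelling a leaving group (fluoride at C8a here, methoxide at C2 in the chosen plan). On structure the chosen plan is better, because O5 and O7 come free from the chain carbonyls and do not have to be forced onto a progressively deactivated ring.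

Alternative 3: The cut is O1–C8a and C4–C4a.
- **Forward step.** CsF would release 3,5-bis(benzyloxy)benzyne A9 from 3,5-bis(benzyloxy)-2-(trimethylsilyl)phenyl trifluoromethanesulfonate A7. Heating 6-[5-(allyloxy)-2-(benzyloxy)-4-methoxyphenyl]-5-methoxy-2,2-dimethyl-4H-1,3-dioxin-4-one A8 would expel acetone to give the aroyl(methoxy)ketene A10. The ketone oxygen would add to the aryne carbon remote from the benzyloxy group, and the aryl anion would add to the ketene carbon. The product A11 is the same compound as 17.
- **In favour.** Fully protected 17 would be reached in one step from two halves. The orientation agrees with the usual preference of 3-alkoxyarynes, and the conditions are neutral. From 17 on it equals the chosen plan, and it is better in that O5 and O7 need no separate benzylation.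
- **Against.** Two short-lived species made by different triggers (fluoride near ambient temperature, heat above about 100 °C) must meet. Ketene dimerisation, aryne–ketene [2+2] addition, an ene reaction of the aryne with the allyl ether and fluoride addition to the ketene are all open. A7 and A8 each need several steps.
- **Comparison.** On structure it uses nothing of ring A beyond its 1,2-relationship. On mechanism the chosen carbonyl condensations have closer precedent than capture of an aryne by an acylketene. The longest linear sequence would be shorter (a point for this alternative), but the total count would not be lower.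

Key step: step 9

Remark on the chemistry: enol ether 10, and hence 14 and 15, are drawn as the Z isomers. O-methylation may give the E isomer or a mixture; this is assumed to be without consequence, because the C8=C9 geometry is lost in the addition–elimination that closes ring C.

Step 1
Reactants: 1 2-hydroxy-4-methoxybenzaldehyde
Product: 3 2,5-dihydroxy-4-methoxybenzaldehyde, via potassium 5-formyl-4-hydroxy-2-methoxyphenyl sulfate 2 (not isolated)
Conditions: K2S2O8 (1.1 equiv), 10% aq NaOH, 0 → 20 °C; then HCl to pH 1, 90 °C
Reagents that add atoms: potassium peroxodisulfate, [K+].[K+].[O-]S(=O)(=O)OOS(=O)(=O)[O-]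
Why: Elbs persulfate oxidation: the phenoxide of 1 attacks a peroxide oxygen through its para carbon (C5, the only open para position), giving aryl sulfate 2, which hot acid hydrolyses to the hydroquinone; salicylaldehydes are classical substrates and unreacted 1 can be recovered.

Step 2
Reactants: 3 2,5-dihydroxy-4-methoxybenzaldehyde
Product: 4 5-(allyloxy)-2-hydroxy-4-methoxybenzaldehyde
Conditions: allyl bromide (1.05 equiv), K2CO3 (1.1 equiv), MeCN, 60 °C
Reagents that add atoms: allyl bromide, C=CCBr
Why: Williamson etherification: the 2-hydroxyl is hydrogen-bonded to the formyl group and its phenoxide is delocalised into it, so with one equivalent of halide the more nucleophilic 5-phenoxide should be alkylated, the classical outcome for 2,5-dihydroxyaryl carbonyl compounds.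

Step 3
Reactants: 4 5-(allyloxy)-2-hydroxy-4-methoxybenzaldehyde
Product: 5 5-(allyloxy)-2-(benzyloxy)-4-methoxybenzaldehyde
Conditions: BnBr (1.3 equiv), K2CO3 (2 equiv), DMF, 60 °C
Reagents that add atoms: benzyl bromide, BrCc1ccccc1
Why: Williamson etherification of the remaining chelated phenol, which needs the dipolar solvent and warming; the allyl ether and the aldehyde are inert.

Step 4
Reactants: 5 5-(allyloxy)-2-(benzyloxy)-4-methoxybenzaldehyde; 6 methyl methoxyacetate
Product: 8 methyl 3-[5-(allyloxy)-2-(benzyloxy)-4-methoxyphenyl]-3-hydroxy-2-methoxypropanoate (racemic mixture of diastereomers), via lithium enolate of methyl methoxyacetate 7 (not isolated)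
Conditions: 6 (1.2 equiv), LiN(iPr)2 (1.15 equiv), THF, −78 °C; then 5, −78 °C; aq NH4Cl
Reagents that add atoms: none
Why: Aldol addition of a preformed lithium ester enolate to a non-enolisable aromatic aldehyde at low temperature; the two new stereocentres form without control and both are removed in steps 5 and 6, so the mixture is carried on.

Step 5
Reactants: 8 methyl 3-[5-(allyloxy)-2-(benzyloxy)-4-methoxyphenyl]-3-hydroxy-2-methoxypropanoate
Product: 9 methyl 3-[5-(allyloxy)-2-(benzyloxy)-4-methoxyphenyl]-2-methoxy-3-oxopropanoate (racemic, enolisable)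
Conditions: Dess–Martin periodinane (1.3 equiv), CH2Cl2, 0 → 23 °C
Reagents that add atoms: none
Why: Dess–Martin oxidation of a benzylic secondary alcohol to the aryl ketone under neutral conditions that leave the allyl and benzyl ethers and the ester untouched; the carbinol stereocentre is removed.

Step 6
Reactants: 9 methyl 3-[5-(allyloxy)-2-(benzyloxy)-4-methoxyphenyl]-2-methoxy-3-oxopropanoate
Product: 10 methyl (2Z)-3-[5-(allyloxy)-2-(benzyloxy)-4-methoxyphenyl]-2,3-dimethoxyprop-2-enoate
Conditions: Cs2CO3 (1.5 equiv), Me2SO4 (1.3 equiv), DMF, 0 → 23 °C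
Reagents that add atoms: dimethyl sulfate, COS(=O)(=O)OC
Why: O-Alkylation of a β-keto ester enolate: the loosely paired cesium enolate in DMF and the hard electrophile favour attack through oxygen, and C-methylation would have to build a fully substituted carbon beside an ortho-substituted aryl ketone; the last stereocentre becomes sp2 and the double-bond geometry does not matter later.

Step 7
Reactants: 11 dehydroacetic acid (3-acetyl-4-hydroxy-6-methyl-2H-pyran-2-one)
Product: 12 methyl 3,5-dioxohexanoate
Conditions: Mg(OMe)2 (2.2 equiv), MeOH, 65 °C; then 2 M HCl, 0 °C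
Reagents that add atoms: methanol, CO (solvent; also supplied as Mg(OMe)2, C[O-].C[O-].[Mg+2])
Why: Methanolysis of the pyranone lactone followed by retro-Claisen loss of the 3-acetyl group as methyl acetate, a known preparation of 12; the magnesium chelate of the product protects it from further cleavage.

Step 8
Reactants: 12 methyl 3,5-dioxohexanoate; 10 methyl (2Z)-3-[5-(allyloxy)-2-(benzyloxy)-4-methoxyphenyl]-2,3-dimethoxyprop-2-enoate
Product: 14 methyl (8Z)-9-[5-(allyloxy)-2-(benzyloxy)-4-methoxyphenyl]-8,9-dimethoxy-3,5,7-trioxonon-8-enoate, via trilithium trianion of methyl 3,5-dioxohexanoate 13 (not isolated)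
Conditions: 12 (2.2 equiv), LiN(iPr)2 (6.6 equiv), THF, −78 → 0 °C; then 10, 0 → 23 °C; AcOH quench; used crude
Reagents that add atoms: none
Why: Claisen-type acylation of a 1,3,5-tricarbonyl trianion by an ester at its terminal, least stabilised carbanion; the second equivalent of trianion deprotonates the more acidic product, and 1,2-addition is expected because the β-carbon of 10 is fully substituted and shielded by the ortho-benzyloxyaryl group.

Step 9
Reactants: 14 methyl (8Z)-9-[5-(allyloxy)-2-(benzyloxy)-4-methoxyphenyl]-8,9-dimethoxy-3,5,7-trioxonon-8-enoate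
Product: 16 2-[5-(allyloxy)-2-(benzyloxy)-4-methoxyphenyl]-5,7-dihydroxy-3-methoxy-4H-chromen-4-one, via ring A acylphloroglucinol enone 15 (not isolated)
Conditions: Mg(OMe)2 (6 equiv), MeOH, 23 → 65 °C; then 1 M HCl, THF–MeOH, 45 °C
Reagents that add atoms: none
Why: Mg(OMe)2 turns 14 into a magnesium polyketonate in which the C6 carbon, acidified by the C5 and C7 carbonyls, adds to the C1 ester carbonyl held nearby in the chelate (6-exo-trig) and methoxide leaves; this is the Claisen-type cyclisation known for 3,5,7-triketo esters under magnesium alkoxide, and the 2-acylcyclohexane-1,3,5-trione enolises irreversibly to acylphloroglucinol 15, which closes ring A. One of the two phenols ortho to the acyl group, equivalent by the symmetry of ring A, then adds to C9 of the β-methoxy enone (6-endo-trig oxa-Michael addition) and the adduct expels methanol, which closes ring C as an aromatic pyranone; the closest known reaction is the addition–elimination by which 2-hydroxyaryl β-alkoxyvinyl ketones give chromones. The acid finish breaks up the magnesium chelates and completes the second closure for any 15 left, also by way of the 1,3-diketone should the enol ether hydrolyse first, since that diketone cyclodehydrates to the same flavone. No stereocentre is formed, and the geometry of the C8=C9 bond disappears in the tetrahedral adduct, so both geometric isomers of 14 converge on 16. The selectivity required is Claisen folding over aldol folding from C2 onto C7 and over lactonisation to a 4-hydroxy-2-pyranone. It is secured by the substrate, in which C7 is a vinylogous ester and so a poor aldol acceptor and C8 bears no acidic hydrogen, and by the non-aqueous magnesium alkoxide medium, in which pyranones reopen while aromatisation of ring A does not reverse.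

Step 10
Reactants: 16 2-[5-(allyloxy)-2-(benzyloxy)-4-methoxyphenyl]-5,7-dihydroxy-3-methoxy-4H-chromen-4-one
Product: 17 2-[5-(allyloxy)-2-(benzyloxy)-4-methoxyphenyl]-5,7-bis(benzyloxy)-3-methoxy-4H-chromen-4-one
Conditions: BnBr (3 equiv), K2CO3 (4 equiv), Bu4NI (cat.), DMF, 70 °C
Reagents that add atoms: benzyl bromide, BrCc1ccccc1
Why: Williamson etherification; the acidic 7-OH reacts readily and the chelated 5-OH needs heat and excess halide, while K2CO3 in DMF favours O- over C-benzylation of the carbonyl-deactivated phloroglucinol ring.

Step 11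
Reactants: 17 2-[5-(allyloxy)-2-(benzyloxy)-4-methoxyphenyl]-5,7-bis(benzyloxy)-3-methoxy-4H-chromen-4-one
Product: 18 5,7-bis(benzyloxy)-2-[2-(benzyloxy)-5-hydroxy-4-methoxyphenyl]-3-methoxy-4H-chromen-4-one
Conditions: Pd(PPh3)4 (5 mol %), morpholine (5 equiv), THF, 23 °C
Reagents that add atoms: none
Why: Tsuji–Trost deallylation: zerovalent palladium ionises the aryl allyl ether to a π-allyl complex that morpholine captures; benzyl ethers and the pyranone are inert, and no oxidant meets the hydroquinone monoether that is set free.

Step 12
Reactants: 18 5,7-bis(benzyloxy)-2-[2-(benzyloxy)-5-hydroxy-4-methoxyphenyl]-3-methoxy-4H-chromen-4-one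
Product: 19 4-(benzyloxy)-5-[5,7-bis(benzyloxy)-3-methoxy-4-oxo-4H-chromen-2-yl]-2-methoxyphenyl acetate
Conditions: Ac2O (1.5 equiv), pyridine (3 equiv), DMAP (5 mol %), CH2Cl2, 0 → 23 °C
Reagents that add atoms: acetic anhydride, CC(=O)OC(C)=O
Why: Nucleophile-catalysed acylation of the only free hydroxyl in the molecule, so no selectivity question arises.

Step 13
Reactants: 19 4-(benzyloxy)-5-[5,7-bis(benzyloxy)-3-methoxy-4-oxo-4H-chromen-2-yl]-2-methoxyphenyl acetate
Product: 20 5-(5,7-dihydroxy-3-methoxy-4-oxo-4H-chromen-2-yl)-4-hydroxy-2-methoxyphenyl acetate (5,7,2',5'-tetrahydroxy-3,4'-dimethoxyflavone 5'-acetate)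
Conditions: H2 (1 atm), 10% Pd/C, EtOAc–THF, 23 °C
Reagents that add atoms: none
Why: Heterogeneous hydrogenolysis of three aryl benzyl ethers under neutral aprotic conditions; the aryl acetate is not cleaved and cannot migrate to O2', which is para to it, and the tetrasubstituted C2=C3 bond of the pyranone should not be reduced at atmospheric pressure.

## Compound list

1 | 2-hydroxy-4-methoxybenzaldehyde | COc1ccc(C=O)c(O)c1 | starting material
2 | potassium 5-formyl-4-hydroxy-2-methoxyphenyl sulfate | COc1cc(O)c(C=O)cc1OS(=O)(=O)[O-].[K+] | intermediate (not isolated)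
3 | 2,5-dihydroxy-4-methoxybenzaldehyde | COc1cc(O)c(C=O)cc1O | intermediate
4 | 5-(allyloxy)-2-hydroxy-4-methoxybenzaldehyde | COc1cc(O)c(C=O)cc1OCC=C | intermediate
5 | 5-(allyloxy)-2-(benzyloxy)-4-methoxybenzaldehyde | COc1cc(OCc2ccccc2)c(C=O)cc1OCC=C | intermediate
6 | methyl methoxyacetate | COCC(=O)OC | starting material
7 | lithium enolate of methyl methoxyacetate (lithium 1,2-dimethoxyethen-1-olate, geometry not defined) | [Li+].COC=C([O-])OC | intermediate (not isolated)
8 | methyl 3-[5-(allyloxy)-2-(benzyloxy)-4-methoxyphenyl]-3-hydroxy-2-methoxypropanoate (racemic mixture of diastereomers) | COC(=O)C(OC)C(O)c1cc(OCC=C)c(OC)cc1OCc1ccccc1 | intermediate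
9 | methyl 3-[5-(allyloxy)-2-(benzyloxy)-4-methoxyphenyl]-2-methoxy-3-oxopropanoate (racemic) | COC(=O)C(OC)C(=O)c1cc(OCC=C)c(OC)cc1OCc1ccccc1 | intermediate
10 | methyl (2Z)-3-[5-(allyloxy)-2-(benzyloxy)-4-methoxyphenyl]-2,3-dimethoxyprop-2-enoate | COC(=O)/C(OC)=C(/OC)c1cc(OCC=C)c(OC)cc1OCc1ccccc1 | intermediate
11 | dehydroacetic acid (3-acetyl-4-hydroxy-6-methyl-2H-pyran-2-one) | CC(=O)c1c(O)cc(C)oc1=O | starting material
12 | methyl 3,5-dioxohexanoate | CC(=O)CC(=O)CC(=O)OC | intermediate
13 | trilithium trianion of methyl 3,5-dioxohexanoate | [Li+].[Li+].[Li+].C=C([O-])C=C([O-])C=C([O-])OC | intermediate (not isolated)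
14 | methyl (8Z)-9-[5-(allyloxy)-2-(benzyloxy)-4-methoxyphenyl]-8,9-dimethoxy-3,5,7-trioxonon-8-enoate | COC(=O)CC(=O)CC(=O)CC(=O)/C(OC)=C(/OC)c1cc(OCC=C)c(OC)cc1OCc1ccccc1 | intermediate
15 | (2Z)-3-[5-(allyloxy)-2-(benzyloxy)-4-methoxyphenyl]-2,3-dimethoxy-1-(2,4,6-trihydroxyphenyl)prop-2-en-1-one | O=C(c1c(O)cc(O)cc1O)/C(OC)=C(/OC)c1cc(OCC=C)c(OC)cc1OCc1ccccc1 | intermediate (not isolated)
16 | 2-[5-(allyloxy)-2-(benzyloxy)-4-methoxyphenyl]-5,7-dihydroxy-3-methoxy-4H-chromen-4-one | COc1cc(OCc2ccccc2)c(-c2oc3cc(O)cc(O)c3c(=O)c2OC)cc1OCC=C | intermediate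
17 | 2-[5-(allyloxy)-2-(benzyloxy)-4-methoxyphenyl]-5,7-bis(benzyloxy)-3-methoxy-4H-chromen-4-one | COc1cc(OCc2ccccc2)c(-c2oc3cc(OCc4ccccc4)cc(OCc4ccccc4)c3c(=O)c2OC)cc1OCC=C | intermediate
18 | 5,7-bis(benzyloxy)-2-[2-(benzyloxy)-5-hydroxy-4-methoxyphenyl]-3-methoxy-4H-chromen-4-one | COc1cc(OCc2ccccc2)c(-c2oc3cc(OCc4ccccc4)cc(OCc4ccccc4)c3c(=O)c2OC)cc1O | intermediate
19 | 4-(benzyloxy)-5-[5,7-bis(benzyloxy)-3-methoxy-4-oxo-4H-chromen-2-yl]-2-methoxyphenyl acetate | COc1cc(OCc2ccccc2)c(-c2oc3cc(OCc4ccccc4)cc(OCc4ccccc4)c3c(=O)c2OC)cc1OC(C)=O | intermediate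
20 | 5-(5,7-dihydroxy-3-methoxy-4-oxo-4H-chromen-2-yl)-4-hydroxy-2-methoxyphenyl acetate (5,7,2',5'-tetrahydroxy-3,4'-dimethoxyflavone 5'-acetate) | COc1cc(O)c(-c2oc3cc(O)cc(O)c3c(=O)c2OC)cc1OC(C)=O | target

## Step count and least certain steps

Total: 13 steps. Longest linear sequence: 12 steps (1 to 20 through steps 1–6 and 8–13); step 7 is a one-step side branch.

**Step 9 (key step).**
- What may go wrong: aldol folding from C2 onto C7, or lactonisation to a pyranone, may compete with Claisen folding. The C4 carbanion may add to C9 with loss of methanol and aromatise to a biaryl resorcinol. Closure of ring C may stall at 15.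
- Fallback: abandon the polyketide folding, leave the route at 5 and return at 17 by an aroyl-transfer flavone synthesis. Pinnick oxidation of 5 (NaClO2, NaH2PO4, 2-methylbut-2-ene, tBuOH–H2O) should give 5-(allyloxy)-2-(benzyloxy)-4-methoxybenzoic acid F1, and (COCl)2 with catalytic DMF should give 5-(allyloxy)-2-(benzyloxy)-4-methoxybenzoyl chloride F2. Separately, 2-methoxy-1-(2,4,6-trihydroxyphenyl)ethan-1-one F3 (from phloroglucinol and methoxyacetonitrile by a Hoesch reaction) would be dibenzylated (BnBr, K2CO3, acetone) to 1-[2,4-bis(benzyloxy)-6-hydroxyphenyl]-2-methoxyethan-1-one F4. Treating F4 with LiN(SiMe3)2 (3.5 equiv, THF, −78 °C) and then F2 should give, by O-aroylation and Baker–Venkataraman transfer in the same flask, 3-[5-(allyloxy)-2-(benzyloxy)-4-methoxyphenyl]-1-[2,4-bis(benzyloxy)-6-hydroxyphenyl]-2-methoxypropane-1,3-dione F5. Cyclodehydration (AcOH, catalytic H2SO4, 60 °C) then gives 17.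

**Step 8.**
- What may go wrong: 1,2-addition to the push–pull ester 10 may be slow, conjugate addition–elimination at its β-carbon may intervene, and proton transfer may return starting materials.
- Fallback: use a more electrophilic carbonyl at a lower oxidation level, leaving at 10 and returning at 14. iBu2AlH (CH2Cl2, −78 °C) should reduce 10 to (2Z)-3-[5-(allyloxy)-2-(benzyloxy)-4-methoxyphenyl]-2,3-dimethoxyprop-2-en-1-ol F6. MnO2 should give (2Z)-3-[5-(allyloxy)-2-(benzyloxy)-4-methoxyphenyl]-2,3-dimethoxyprop-2-enal F7. Aldol addition of trianion 13 to F7 at −78 °C should give methyl (8Z)-9-[5-(allyloxy)-2-(benzyloxy)-4-methoxyphenyl]-7-hydroxy-8,9-dimethoxy-3,5-dioxonon-8-enoate F8. Dess–Martin periodinane or MnO2 then oxidises the allylic carbinol to 14.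

**Step 6.**
- What may go wrong: C-methylation of the enolate at the carbon between the two carbonyls may compete, leaving no enol ether.
- Fallback: avoid the carbanion altogether, leaving at 9 and returning at 10. HC(OMe)3 with catalytic TsOH in MeOH at 50 °C should convert the aryl ketone into the dimethyl ketal methyl 3-[5-(allyloxy)-2-(benzyloxy)-4-methoxyphenyl]-2,3,3-trimethoxypropanoate F9. Continued heating with the acid in toluene, with removal of methanol, eliminates one methoxy group to give 10.

**Step 1 (and the selective alkylation of step 2).**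
- What may go wrong: the persulfate oxidation may stop at low conversion and degrade the aldehyde. In step 2, double alkylation or alkylation at O2 may erode the yield of 4.
- Fallback: install the oxygen through a halide, which never requires two free phenols; it leaves at 1 and returns at 5. Benzylation of 1 (BnBr, K2CO3, DMF) gives 2-(benzyloxy)-4-methoxybenzaldehyde F10. Bromination (NBS, MeCN) should go para to the benzyloxy group to give 2-(benzyloxy)-5-bromo-4-methoxybenzaldehyde F11. Miyaura borylation (bis(pinacolato)diboron, PdCl2(dppf), KOAc, dioxane, 85 °C) gives 2-(benzyloxy)-4-methoxy-5-(4,4,5,5-tetramethyl-1,3,2-dioxaborolan-2-yl)benzaldehyde F12. Oxidation with NaBO3·4H2O in THF–H2O gives 2-(benzyloxy)-5-hydroxy-4-methoxybenzaldehyde F13, which is allylated (allyl bromide, K2CO3, DMF) to 5.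

**Step 10.**
- What may go wrong: etherification of the chelated O5 may be incomplete, and forcing it may cause C-benzylation at C6 or C8.
- Fallback: rely on chelation and leave O5 unprotected, leaving at 16 and returning at 20. One equivalent of BnBr with K2CO3 in acetone at 40 °C should give 2-[5-(allyloxy)-2-(benzyloxy)-4-methoxyphenyl]-7-(benzyloxy)-5-hydroxy-3-methoxy-4H-chromen-4-one F14. Pd(PPh3)4 and morpholine then give 7-(benzyloxy)-2-[2-(benzyloxy)-5-hydroxy-4-methoxyphenyl]-5-hydroxy-3-methoxy-4H-chromen-4-one F15. Ac2O (1.05 equiv) in pyridine at 0 °C should acylate only O5', giving 4-(benzyloxy)-5-[7-(benzyloxy)-5-hydroxy-3-methoxy-4-oxo-4H-chromen-2-yl]-2-methoxyphenyl acetate F16. Hydrogenolysis as in step 13 gives 20.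

## Further compounds

F1 | step 9 | 5-(allyloxy)-2-(benzyloxy)-4-methoxybenzoic acid | COc1cc(OCc2ccccc2)c(C(=O)O)cc1OCC=C
F2 | step 9 | 5-(allyloxy)-2-(benzyloxy)-4-methoxybenzoyl chloride | COc1cc(OCc2ccccc2)c(C(=O)Cl)cc1OCC=C
F3 | step 9 | 2-methoxy-1-(2,4,6-trihydroxyphenyl)ethan-1-one | COCC(=O)c1c(O)cc(O)cc1O
F4 | step 9 | 1-[2,4-bis(benzyloxy)-6-hydroxyphenyl]-2-methoxyethan-1-one | COCC(=O)c1c(O)cc(OCc2ccccc2)cc1OCc1ccccc1
F5 | step 9 | 3-[5-(allyloxy)-2-(benzyloxy)-4-methoxyphenyl]-1-[2,4-bis(benzyloxy)-6-hydroxyphenyl]-2-methoxypropane-1,3-dione (racemic, enolisable) | COC(C(=O)c1c(O)cc(OCc2ccccc2)cc1OCc1ccccc1)C(=O)c1cc(OCC=C)c(OC)cc1OCc1ccccc1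
F6 | step 8 | (2Z)-3-[5-(allyloxy)-2-(benzyloxy)-4-methoxyphenyl]-2,3-dimethoxyprop-2-en-1-ol | OC/C(OC)=C(/OC)c1cc(OCC=C)c(OC)cc1OCc1ccccc1
F7 | step 8 | (2Z)-3-[5-(allyloxy)-2-(benzyloxy)-4-methoxyphenyl]-2,3-dimethoxyprop-2-enal | O=C/C(OC)=C(/OC)c1cc(OCC=C)c(OC)cc1OCc1ccccc1
F8 | step 8 | methyl (8Z)-9-[5-(allyloxy)-2-(benzyloxy)-4-methoxyphenyl]-7-hydroxy-8,9-dimethoxy-3,5-dioxonon-8-enoate (racemic) | COC(=O)CC(=O)CC(=O)CC(O)/C(OC)=C(/OC)c1cc(OCC=C)c(OC)cc1OCc1ccccc1
F9 | step 6 | methyl 3-[5-(allyloxy)-2-(benzyloxy)-4-methoxyphenyl]-2,3,3-trimethoxypropanoate (racemic) | COC(=O)C(OC)C(OC)(OC)c1cc(OCC=C)c(OC)cc1OCc1ccccc1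
F10 | step 1 | 2-(benzyloxy)-4-methoxybenzaldehyde | COc1ccc(C=O)c(OCc2ccccc2)c1
F11 | step 1 | 2-(benzyloxy)-5-bromo-4-methoxybenzaldehyde | COc1cc(OCc2ccccc2)c(C=O)cc1Br
F12 | step 1 | 2-(benzyloxy)-4-methoxy-5-(4,4,5,5-tetramethyl-1,3,2-dioxaborolan-2-yl)benzaldehyde | COc1cc(OCc2ccccc2)c(C=O)cc1B1OC(C)(C)C(C)(C)O1
F13 | step 1 | 2-(benzyloxy)-5-hydroxy-4-methoxybenzaldehyde | COc1cc(OCc2ccccc2)c(C=O)cc1O
F14 | step 10 | 2-[5-(allyloxy)-2-(benzyloxy)-4-methoxyphenyl]-7-(benzyloxy)-5-hydroxy-3-methoxy-4H-chromen-4-one | COc1cc(OCc2ccccc2)c(-c2oc3cc(OCc4ccccc4)cc(O)c3c(=O)c2OC)cc1OCC=C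
F15 | step 10 | 7-(benzyloxy)-2-[2-(benzyloxy)-5-hydroxy-4-methoxyphenyl]-5-hydroxy-3-methoxy-4H-chromen-4-one | COc1cc(OCc2ccccc2)c(-c2oc3cc(OCc4ccccc4)cc(O)c3c(=O)c2OC)cc1O
F16 | step 10 | 4-(benzyloxy)-5-[7-(benzyloxy)-5-hydroxy-3-methoxy-4-oxo-4H-chromen-2-yl]-2-methoxyphenyl acetate | COc1cc(OCc2ccccc2)c(-c2oc3cc(OCc4ccccc4)cc(O)c3c(=O)c2OC)cc1OC(C)=O
A1 | alternative 1 | 1,5-bis(benzyloxy)-2-iodo-3-(methoxymethoxy)benzene | COCOc1cc(OCc2ccccc2)cc(OCc2ccccc2)c1I
A2 | alternative 1 | 1-[2-(benzyloxy)-4-methoxy-5-(methoxymethoxy)phenyl]-2-methoxyethan-1-one | COCC(=O)c1cc(OCOC)c(OC)cc1OCc1ccccc1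
A3 | alternative 1 | 1-[2,4-bis(benzyloxy)-6-(methoxymethoxy)phenyl]-3-[2-(benzyloxy)-4-methoxy-5-(methoxymethoxy)phenyl]-2-methoxypropane-1,3-dione (racemic, enolisable) | COCOc1cc(OCc2ccccc2)cc(OCc2ccccc2)c1C(=O)C(OC)C(=O)c1cc(OCOC)c(OC)cc1OCc1ccccc1
A4 | alternative 2 | 1-[5-(allyloxy)-2-(benzyloxy)-4-methoxyphenyl]-2-methoxyethan-1-one | COCC(=O)c1cc(OCC=C)c(OC)cc1OCc1ccccc1
A5 | alternative 2 | 2,4,6-trifluorobenzoyl chloride | O=C(Cl)c1c(F)cc(F)cc1F
A6 | alternative 2 | 2-[5-(allyloxy)-2-(benzyloxy)-4-methoxyphenyl]-5,7-difluoro-3-methoxy-4H-chromen-4-one | COc1cc(OCc2ccccc2)c(-c2oc3cc(F)cc(F)c3c(=O)c2OC)cc1OCC=C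
A7 | alternative 3 | 3,5-bis(benzyloxy)-2-(trimethylsilyl)phenyl trifluoromethanesulfonate | C[Si](C)(C)c1c(OS(=O)(=O)C(F)(F)F)cc(OCc2ccccc2)cc1OCc1ccccc1
A8 | alternative 3 | 6-[5-(allyloxy)-2-(benzyloxy)-4-methoxyphenyl]-5-methoxy-2,2-dimethyl-4H-1,3-dioxin-4-one | COC1=C(c2cc(OCC=C)c(OC)cc2OCc2ccccc2)OC(C)(C)OC1=O
A9 | alternative 3 | 3,5-bis(benzyloxy)benzyne | C1#CC(OCc2ccccc2)=CC(OCc2ccccc2)=C1
A10 | alternative 3 | 3-[5-(allyloxy)-2-(benzyloxy)-4-methoxyphenyl]-2-methoxy-3-oxoprop-1-en-1-one (aroyl(methoxy)ketene) | COC(=C=O)C(=O)c1cc(OCC=C)c(OC)cc1OCc1ccccc1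
A11 | alternative 3 | 2-[5-(allyloxy)-2-(benzyloxy)-4-methoxyphenyl]-5,7-bis(benzyloxy)-3-methoxy-4H-chromen-4-one (identical with 17) | COc1cc(OCc2ccccc2)c(-c2oc3cc(OCc4ccccc4)cc(OCc4ccccc4)c3c(=O)c2OC)cc1OCC=C
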